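## Analysis of the target

The target 26 is a benzofuran substituted at every position except C7. It carries a 4-hydroxy-2-methoxyphenyl ring on C2, a formyl group on C3, a free hydroxyl on C4, a 3-hydroxy-3-methylbutyl chain (a hydrated prenyl group) on C5 and a methoxy group on C6. There is no stereocentre, so every difficulty is one of regiochemistry and of functional-group tolerance. The benzo ring is a phloroglucinol nucleus whose three oxygens must end up different (ring oxygen O1, free OH at C4, OMe at C6), with the carbon chain placed between the C4 and C6 oxygens and not at C7. The sensitive groups are the aryl aldehyde, the two phenols and the tertiary alcohol; the tertiary alcohol sits ortho to the C4 phenol and would close to a 2,2-dimethylchroman under acid. The formyl carbon must go to C3 although C7 (between O1 and the methoxy group, para to the C4 oxygen) is about as activated towards electrophiles. The strategy rests on one feature: the aryl group on C2 and the formyl carbon on C3 sit on adjacent carbons of the furan enol-ether bond C2=C3. That is the pattern left when boron on C2 hands a group to C2 while an electrophile adds to C3.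

## Retrosynthetic reasoning

**26 to 25 (two O–benzyl bonds).** The phenols are unmasked last by hydrogenolysis. Benzyl ethers survive the lithiation, the oxidant and the acid used earlier. Their removal is neutral, which matters because the free C4 phenol and the tertiary alcohol must never meet acid together.

**25 to 24 (acetal C–O bonds, O–Si bond).** Aqueous acid turns the dimethyl acetal into the formyl group and removes the silyl ether. This is done while the C4 oxygen is still benzylated, so the tertiary alcohol cannot cyclise onto it.

**24 to 15, 18 and 19 (C2–C1' and C3–CH bonds).** Both substituents of the furan double bond are cut in one disconnection. Lithiation of 15 at C2 and addition to boronate 18 give a borate (21). A formyl-cation equivalent made from 19 should attack C3 while the aryl group moves from boron to C2, and oxidation restores the furan. The gain is that the regiochemistry is dictated by where boron sits: no electrophilic formylation has to choose between C3 and C7, no transition metal is needed, and the formyl carbon arrives at the aldehyde oxidation level.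

**18 to 17 to 16 (C–B bond, O–benzyl bond).** The boronate comes from the aryl bromide by borylation, after benzylation of the commercial bromophenol.

**15 to 14 to 12 (O–Si bond, tertiary C–O bond).** The protected tertiary alcohol is traced to a prenyl group by Markovnikov hydration. The hydration is placed after benzylation of the C4 oxygen and is done by a radical process, because a cationic hydration of an ortho-prenyl phenol would give the chroman.

**12 to 11 to 9 to 7 and 8 (O–benzyl bond, C5–CH2 bond, O–allyl bond).** The chain is attached by an aromatic Claisen rearrangement of the 1,1-dimethylallyl ether 9. C5 is the only ortho position of the C4 oxygen that carries hydrogen, so the shift must deliver the prenyl group there. Direct C-prenylation of the phloroglucinol nucleus would give mixtures with C7.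

**7 to 6 to 5 to 2 and 3 (C2–CO2H bond, then O1–C2 and C2–C3 bonds).** The furan ring is made by alkylation and aldol condensation of the symmetric dihydroxy aldehyde 2 with 3, then saponification and decarboxylation. Because 2 is symmetric, either hydroxyl gives the same benzofuran. The hydroxyl left over becomes the C4 phenol and is thereby told apart from the C6 methoxy group. The annulation precedes the chain because a prenylated aldehyde would have two different hydroxyls, and because decarboxylation at 200 °C would not spare a hydrated chain next to a phenol.

**2 to 1 (O–methyl bond).** Methylation of the most acidic hydroxyl of 1, para to the formyl group.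

## Alternatives that were turned down

**Alternative 1:** Perkin ring contraction of a 3-chlorocoumarin.
- Disconnection: the O1–C2 bond of the furan. The 3-chlorocoumarin A2 is contracted to the 3-methylbenzofuran-2-carboxylic acid A1.
- Forward key step: aqueous NaOH opens the lactone of A2; the phenoxide displaces the vinylic chloride by addition–elimination and closes the furan.
- For: a long-established, scalable ring construction. A2 should come in one Pechmann condensation and a chlorination. The C3 carbon is present from the start, so no C3-versus-C7 question arises. No organometallic or unprecedented step is needed, and on that point this alternative is stronger than the chosen route.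
- Against: A1 has the wrong function on both furan carbons. The methyl group must be oxidised to formyl on a very electron-rich ring, and the acid must be exchanged for the aryl ring. C4 and C6 both carry methoxy groups, so the C4 hydroxyl must be uncovered selectively late. The C5 chain is missing and would have to be pushed in between two methoxy groups.
- Comparison: some eight further operations, several with selectivity problems, follow its key step. The chosen strategy sets the aryl ring and the formyl oxidation level in one operation on a benzofuran (15) that already carries the correct C4/C5/C6 pattern.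

**Alternative 2:** Danheiser benzannulation building the benzo ring on a furan.
- Disconnection: four bonds of the benzene ring (C7–C7a, C6–C7, C4–C5, C3a–C4). The furyl diazoketone A4 and the methoxyalkyne A5 give the benzofuran ester A3.
- Forward key step: photochemical Wolff rearrangement of A4, [2+2] addition to A5, four-electron opening of the cyclobutenone and 6π closure onto the free furan β-carbon, then tautomerisation to the C4 phenol.
- For: highly convergent. The key step creates the free C4 hydroxyl, the C5 chain and the C6 methoxy group in the right places at once. The chosen route spends steps 5 to 9 on that; here Alternative 2 is clearly stronger.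
- Against: A4 is a trisubstituted furan carrying aryl, ester and diazoketone groups and would itself need a multistep synthesis. A5 is a sensitive alkoxyalkyne. The sequence needs photochemistry on a diazo compound. The C3 ester of A3 lies one oxidation level too high and must be reduced and re-oxidised next to a free phenol.
- Comparison: the fragment syntheses make the route longer overall. The chosen strategy starts from cheap aromatics and brings the formyl carbon in at the correct oxidation level.

**Alternative 3:** Rhodium carbenoid C–H insertion closing C2–C3, then aromatisation.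
- Disconnection: the C2–C3 bond. The aryl diazoacetate A7, whose ortho oxygen carries the arylmethyl group, gives the cis-dihydrobenzofuran A6. In A6 the C4 oxygen and C5 are tied as a dihydrocoumarin.
- Forward key step: Rh2(OAc)4 decomposes A7 and the metal carbene inserts into the benzylic C–H bond of the ether, closing the five-membered ring.
- For: the insertion is a known reaction type for 2-aryl-dihydrobenzofurans, so its key step is better precedented than the chosen one. The lactone tether elegantly differentiates the C4 oxygen and carries the C5 chain.
- Against: two stereocentres are made only to be destroyed by a later dehydrogenation. A7 contains a 2,4-dialkoxybenzyl aryl ether that is acid-labile, and electron-rich rings that invite cyclopropanation or insertion into methoxy C–H bonds. After aromatisation the C3 ester and the lactone are both electrophiles, so the double methyl addition that opens the lactone to the tertiary alcohol would compete with the ester. The ester also needs redox adjustment to the aldehyde.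
- Comparison: the chosen strategy creates the same C2-aryl/C3-carbon relationship with no stereocentres, no dehydrogenation and no redox correction, in fewer steps after the coupling.

Key step: step 12

Assumption: the carbonate 8 is treated as a purchasable reagent; it is otherwise available in one operation from 2-methylbut-3-en-2-ol and di-tert-butyl dicarbonate.

## Route

Step 1
Reactants: 1 2,4,6-trihydroxybenzaldehyde
Product: 2 2,6-dihydroxy-4-methoxybenzaldehyde
Conditions: Me2SO4 (1.0 equiv), K2CO3 (1.0 equiv), acetone, rt
Reagents that add atoms: dimethyl sulfate, COS(=O)(=O)OC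
Why: Selective O-alkylation of the most acidic phenol: the C4 hydroxyl is para to the formyl group and cannot chelate to it, so with one equivalent of base and methylating agent its phenoxide should form and react first; the product is symmetric, which makes the two remaining hydroxyls equivalent for step 2.

Step 2
Reactants: 2 2,6-dihydroxy-4-methoxybenzaldehyde; 3 ethyl bromoacetate
Product: 5 ethyl 4-hydroxy-6-methoxybenzofuran-2-carboxylate, via aryloxyacetate 4 (not isolated)
Conditions: K2CO3, DMF, rt; then 90 °C
Reagents that add atoms: none
Why: Williamson O-alkylation followed by intramolecular aldol condensation of the ester enolate on the formyl group (Rap–Stoermer-type benzofuran annulation); either hydroxyl of symmetric 2 gives the same product, the second hydroxyl of 4 is held by a hydrogen bond to the formyl group and should not be alkylated at room temperature, and it becomes the C4 phenol.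

Step 3
Reactants: 5 ethyl 4-hydroxy-6-methoxybenzofuran-2-carboxylate
Product: 6 4-hydroxy-6-methoxybenzofuran-2-carboxylic acid
Conditions: NaOH, EtOH/H2O, reflux; then HCl (aq)
Reagents that add atoms: sodium hydroxide, [Na+].[OH-]
Why: Ester saponification; the benzofuran and the phenol are stable to aqueous base.

Step 4
Reactants: 6 4-hydroxy-6-methoxybenzofuran-2-carboxylic acid
Product: 7 6-methoxybenzofuran-4-ol
Conditions: Cu powder, quinoline, 200 °C
Reagents that add atoms: none
Why: Copper-mediated thermal protodecarboxylation of a heteroaryl 2-carboxylic acid, the classical end of the bromoacetate benzofuran synthesis; it is run before the chain is introduced so that nothing heat- or acid-sensitive is present.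

Step 5
Reactants: 7 6-methoxybenzofuran-4-ol; 8 tert-butyl 2-methylbut-3-en-2-yl carbonate
Product: 9 6-methoxy-4-[(2-methylbut-3-en-2-yl)oxy]benzofuran
Conditions: Pd(PPh3)4 (cat.), THF, 0 °C to rt
Reagents that add atoms: none
Why: Decarboxylative Tsuji–Trost O-allylation: zerovalent palladium ionises the tertiary allylic carbonate, the tert-butoxide released deprotonates the phenol, and the phenoxide attacks the more substituted allyl terminus to give the 1,1-dimethylallyl ether needed for the rearrangement.

Step 6
Reactants: 9 6-methoxy-4-[(2-methylbut-3-en-2-yl)oxy]benzofuran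
Product: 11 6-methoxy-5-(3-methylbut-2-en-1-yl)benzofuran-4-ol, via cyclohexadienone 10 (not isolated)
Conditions: PhNEt2, 160 °C
Reagents that add atoms: none
Why: Aromatic Claisen rearrangement ([3,3] shift): C5 is the only ortho carbon of the C4 oxygen that bears hydrogen (the other is the ring fusion C3a), so the allyl group is delivered to C5 with transposition to the linear prenyl group and 10 tautomerises to the phenol; the basic solvent suppresses acid-catalysed closure to a chroman.

Step 7
Reactants: 11 6-methoxy-5-(3-methylbut-2-en-1-yl)benzofuran-4-ol
Product: 12 4-(benzyloxy)-6-methoxy-5-(3-methylbut-2-en-1-yl)benzofuran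
Conditions: BnBr, K2CO3, DMF, rt
Reagents that add atoms: benzyl bromide, BrCc1ccccc1
Why: Williamson benzylation of the only hydroxyl; capping the C4 oxygen now prevents any later cyclisation of the side chain onto it.

Step 8
Reactants: 12 4-(benzyloxy)-6-methoxy-5-(3-methylbut-2-en-1-yl)benzofuran
Product: 14 4-[4-(benzyloxy)-6-methoxybenzofuran-5-yl]-2-methylbutan-2-ol, via tertiary hydroperoxide 13 (not isolated)
Conditions: Co(acac)2 (cat.), PhSiH3, O2 (1 atm), THF, rt; then PPh3
Reagents that add atoms: dioxygen, O=O
Why: Mukaiyama hydration: hydrogen-atom transfer from a cobalt hydride to the trisubstituted alkene gives the tertiary radical, which is trapped by O2 (Markovnikov) and the peroxide is reduced to the alcohol; the radical course avoids the carbocation chemistry that endangers the acid-sensitive benzofuran, and the aromatic furan C2=C3 bond should react far more slowly than the isolated alkene.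

Step 9
Reactants: 14 4-[4-(benzyloxy)-6-methoxybenzofuran-5-yl]-2-methylbutan-2-ol
Product: 15 4-(benzyloxy)-6-methoxy-5-[3-methyl-3-(triethylsilyloxy)butyl]benzofuran
Conditions: TESOTf, 2,6-lutidine, CH2Cl2, −78 to 0 °C
Reagents that add atoms: triethylsilyl trifluoromethanesulfonate, CC[Si](CC)(CC)OS(=O)(=O)C(F)(F)F
Why: Silylation of a tertiary alcohol needs the silyl triflate; the lutidine buffer protects the benzofuran, and the silyl ether removes the only acidic proton before the lithiation.

Step 10
Reactants: 16 4-bromo-3-methoxyphenol
Product: 17 4-(benzyloxy)-1-bromo-2-methoxybenzene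
Conditions: BnBr, K2CO3, DMF, rt
Reagents that add atoms: benzyl bromide, BrCc1ccccc1
Why: Williamson benzylation of the phenol.

Step 11
Reactants: 17 4-(benzyloxy)-1-bromo-2-methoxybenzene
Product: 18 2-[4-(benzyloxy)-2-methoxyphenyl]-4,4,5,5-tetramethyl-1,3,2-dioxaborolane
Conditions: B2pin2, Pd(dppf)Cl2 (cat.), KOAc, 1,4-dioxane, 90 °C
Reagents that add atoms: bis(pinacolato)diboron, CC1(C)OB(OC1(C)C)B1OC(C)(C)C(C)(C)O1
Why: Miyaura borylation of an electron-rich aryl bromide; the weak acetate base prevents Suzuki homocoupling.

Step 12
Reactants: 15 4-(benzyloxy)-6-methoxy-5-[3-methyl-3-(triethylsilyloxy)butyl]benzofuran; 18 2-[4-(benzyloxy)-2-methoxyphenyl]-4,4,5,5-tetramethyl-1,3,2-dioxaborolane; 19 trimethyl orthoformate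
Product: 24 4-(benzyloxy)-2-[4-(benzyloxy)-2-methoxyphenyl]-3-(dimethoxymethyl)-6-methoxy-5-[3-methyl-3-(triethylsilyloxy)butyl]benzofuran, via 2-lithiobenzofuran 20 (not isolated), via lithium borate complex 21 (not isolated), via 2-boryl-2,3-dihydrobenzofuran 22 (not isolated), via hemiketal 23 (not isolated)
Conditions: n-BuLi, THF, −78 °C; then 18, −78 to 0 °C; then [(MeO)2CH]BF4 (pre-formed from 19 and BF3·OEt2, CH2Cl2, −30 °C), −78 to 0 °C; then NaOH, H2O2, THF/H2O, 0 °C; then PPTS (cat.), 4 Å MS, CH2Cl2, rt
Reagents that add atoms: none
Why: Proposed new method: n-BuLi removes the most acidic proton of 15, C2–H, to give 20, which adds to the boron of 18 to form the tetracoordinate borate 21, whose C2=C3 bond is an enol ether with an anionic boron on C2 and is therefore strongly nucleophilic at C3. The dimethoxycarbenium ion made from 19 is expected to attack C3 (C3–CH(OMe)2 bond) while the aryl group shifts from boron to C2 anti to the incoming electrophile (C2–C1' bond), giving the α-boryl ether 22; no ring is closed. The closest known reaction types are the electrophile-induced 1,2-metallate rearrangement of indol-2-yl and furan-2-yl boronate complexes in three-component couplings and the halogen-induced alkyl transfer in benzofuran-2-yl borates; a dialkoxycarbenium electrophile on a benzofuran-2-yl borate is without precedent. Hydroperoxide then oxidises the C2–B bond with retention to the hemiketal 23, and a trace of acid under water-free conditions removes water across C2–C3, which restores the aromatic furan and leaves the acetal intact. The two stereocentres of 22 and 23 (aryl and acetal groups trans, set by the anti migration) are transient and vanish in 24. The step needs lithiation at C2 and not C7, and attack at C3 and not at C7 or the aryl ring: the kinetic acidity of the furan α-proton at −78 °C secures the first, and the negative charge of the borate together with aryl being the only group on boron able to migrate secures the second. The carbenium salt is pre-formed and freed of excess BF3 so that no Lewis acid competes for the borate, and the anhydrous dehydration avoids a ring-opened keto phenol that could close again on the wrong carbon.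

Step 13
Reactants: 24 4-(benzyloxy)-2-[4-(benzyloxy)-2-methoxyphenyl]-3-(dimethoxymethyl)-6-methoxy-5-[3-methyl-3-(triethylsilyloxy)butyl]benzofuran
Product: 25 4-(benzyloxy)-2-[4-(benzyloxy)-2-methoxyphenyl]-5-(3-hydroxy-3-methylbutyl)-6-methoxybenzofuran-3-carbaldehyde
Conditions: 1 M HCl, THF, rt
Reagents that add atoms: water, O
Why: Acid hydrolysis of the dimethyl acetal and of the triethylsilyl ether in one operation; the C4 oxygen is still benzylated, so the liberated tertiary alcohol cannot close to a chroman, and dilute acid at room temperature should not ionise it.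

Step 14
Reactants: 25 4-(benzyloxy)-2-[4-(benzyloxy)-2-methoxyphenyl]-5-(3-hydroxy-3-methylbutyl)-6-methoxybenzofuran-3-carbaldehyde
Product: 26 4-hydroxy-2-(4-hydroxy-2-methoxyphenyl)-5-(3-hydroxy-3-methylbutyl)-6-methoxybenzofuran-3-carbaldehyde
Conditions: H2 (1 atm), Pd/C, EtOAc, rt
Reagents that add atoms: none
Why: Hydrogenolysis of both benzyl ethers under neutral conditions; the formyl group is a vinylogous formate (conjugated with O1 through C2=C3), which lowers its tendency to be reduced, and the tetrasubstituted furan double bond should resist hydrogenation.

## Compound list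

1 | 2,4,6-trihydroxybenzaldehyde | O=Cc1c(O)cc(O)cc1O | starting material
2 | 2,6-dihydroxy-4-methoxybenzaldehyde | COc1cc(O)c(C=O)c(O)c1 | intermediate
3 | ethyl bromoacetate | CCOC(=O)CBr | starting material
4 | ethyl 2-(2-formyl-3-hydroxy-5-methoxyphenoxy)acetate | CCOC(=O)COc1cc(OC)cc(O)c1C=O | intermediate (not isolated)
5 | ethyl 4-hydroxy-6-methoxybenzofuran-2-carboxylate | CCOC(=O)c1cc2c(O)cc(OC)cc2o1 | intermediate
6 | 4-hydroxy-6-methoxybenzofuran-2-carboxylic acid | O=C(O)c1cc2c(O)cc(OC)cc2o1 | intermediate
7 | 6-methoxybenzofuran-4-ol | COc1cc(O)c2ccoc2c1 | intermediate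
8 | tert-butyl 2-methylbut-3-en-2-yl carbonate | CC(C)(C)OC(=O)OC(C)(C)C=C | starting material
9 | 6-methoxy-4-[(2-methylbut-3-en-2-yl)oxy]benzofuran | C=CC(C)(C)Oc1cc(OC)cc2occc12 | intermediate
10 | 6-methoxy-5-(3-methylbut-2-en-1-yl)benzofuran-4(5H)-one (racemic, transient) | COC1=Cc2occc2C(=O)C1CC=C(C)C | intermediate (not isolated)
11 | 6-methoxy-5-(3-methylbut-2-en-1-yl)benzofuran-4-ol | COc1cc2occc2c(O)c1CC=C(C)C | intermediate
12 | 4-(benzyloxy)-6-methoxy-5-(3-methylbut-2-en-1-yl)benzofuran | COc1cc2occc2c(OCc3ccccc3)c1CC=C(C)C | intermediate
13 | 4-(benzyloxy)-5-(3-hydroperoxy-3-methylbutyl)-6-methoxybenzofuran | COc1cc2occc2c(OCc3ccccc3)c1CCC(C)(C)OO | intermediate (not isolated)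
14 | 4-[4-(benzyloxy)-6-methoxybenzofuran-5-yl]-2-methylbutan-2-ol | COc1cc2occc2c(OCc3ccccc3)c1CCC(C)(C)O | intermediate
15 | 4-(benzyloxy)-6-methoxy-5-[3-methyl-3-(triethylsilyloxy)butyl]benzofuran | CC[Si](CC)(CC)OC(C)(C)CCc1c(OC)cc2occc2c1OCc1ccccc1 | intermediate
16 | 4-bromo-3-methoxyphenol | COc1cc(O)ccc1Br | starting material
17 | 4-(benzyloxy)-1-bromo-2-methoxybenzene | COc1cc(OCc2ccccc2)ccc1Br | intermediate
18 | 2-[4-(benzyloxy)-2-methoxyphenyl]-4,4,5,5-tetramethyl-1,3,2-dioxaborolane | COc1cc(OCc2ccccc2)ccc1B1OC(C)(C)C(C)(C)O1 | intermediate
19 | trimethyl orthoformate | COC(OC)OC | starting material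
20 | [4-(benzyloxy)-6-methoxy-5-[3-methyl-3-(triethylsilyloxy)butyl]benzofuran-2-yl]lithium | [Li]c1cc2c(OCc3ccccc3)c(CCC(C)(C)O[Si](CC)(CC)CC)c(OC)cc2o1 | intermediate (not isolated)
21 | lithium [4-(benzyloxy)-2-methoxyphenyl][4-(benzyloxy)-6-methoxy-5-[3-methyl-3-(triethylsilyloxy)butyl]benzofuran-2-yl](pinacolato)borate | [Li+].COc1cc(OCc2ccccc2)ccc1[B-]3(OC(C)(C)C(C)(C)O3)c4cc5c(OCc6ccccc6)c(CCC(C)(C)O[Si](CC)(CC)CC)c(OC)cc5o4 | intermediate (not isolated)
22 | 4-(benzyloxy)-2-[4-(benzyloxy)-2-methoxyphenyl]-3-(dimethoxymethyl)-6-methoxy-2-(4,4,5,5-tetramethyl-1,3,2-dioxaborolan-2-yl)-5-[3-methyl-3-(triethylsilyloxy)butyl]-2,3-dihydrobenzofuran (aryl and dimethoxymethyl trans; racemic, one enantiomer drawn) | COC(OC)[C@@H]1c2c(OCc3ccccc3)c(CCC(C)(C)O[Si](CC)(CC)CC)c(OC)cc2O[C@@]1(B3OC(C)(C)C(C)(C)O3)c4ccc(OCc5ccccc5)cc4OC | intermediate (not isolated)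
23 | 4-(benzyloxy)-2-[4-(benzyloxy)-2-methoxyphenyl]-3-(dimethoxymethyl)-6-methoxy-5-[3-methyl-3-(triethylsilyloxy)butyl]-2,3-dihydrobenzofuran-2-ol (hemiketal; racemic, one enantiomer drawn) | COC(OC)[C@@H]1c2c(OCc3ccccc3)c(CCC(C)(C)O[Si](CC)(CC)CC)c(OC)cc2O[C@@]1(O)c4ccc(OCc5ccccc5)cc4OC | intermediate (not isolated)
24 | 4-(benzyloxy)-2-[4-(benzyloxy)-2-methoxyphenyl]-3-(dimethoxymethyl)-6-methoxy-5-[3-methyl-3-(triethylsilyloxy)butyl]benzofuran | COC(OC)c1c(-c2ccc(OCc3ccccc3)cc2OC)oc2cc(OC)c(CCC(C)(C)O[Si](CC)(CC)CC)c(OCc3ccccc3)c12 | intermediate
25 | 4-(benzyloxy)-2-[4-(benzyloxy)-2-methoxyphenyl]-5-(3-hydroxy-3-methylbutyl)-6-methoxybenzofuran-3-carbaldehyde | O=Cc1c(-c2ccc(OCc3ccccc3)cc2OC)oc2cc(OC)c(CCC(C)(C)O)c(OCc3ccccc3)c12 | intermediate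
26 | 4-hydroxy-2-(4-hydroxy-2-methoxyphenyl)-5-(3-hydroxy-3-methylbutyl)-6-methoxybenzofuran-3-carbaldehyde | COc1cc(O)ccc1-c1oc2cc(OC)c(CCC(C)(C)O)c(O)c2c1C=O | target

## Step count and least certain steps

Total step count: 14. Longest linear sequence: 12 steps (steps 1 to 9, then 12 to 14); the boronate branch (steps 10 and 11) has 2 steps.

**Step 12 (key step, proposed new method).**
- What may go wrong: ipso attack of the carbenium ion at a boron-bearing carbon, so that the acetal is introduced without aryl migration or the borate is simply cleaved; methyl transfer from the carbenium ion in place of C–C bond formation; and, during the basic oxidation, ring opening of the hemiketal with β-elimination of methoxide and closure through the other carbonyl, which would scramble the regiochemistry. NaBO3·4H2O is a milder oxidant if the last process shows.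
- Fallback with known chemistry, from 15 back to 25: lithiation as in step 12 gives 20, which is transmetalated with ZnCl2 to [4-(benzyloxy)-6-methoxy-5-[3-methyl-3-(triethylsilyloxy)butyl]benzofuran-2-yl]zinc chloride F1. F1 is coupled with bromide 17 under Pd(PPh3)4 catalysis (Negishi coupling) to 4-(benzyloxy)-2-[4-(benzyloxy)-2-methoxyphenyl]-6-methoxy-5-[3-methyl-3-(triethylsilyloxy)butyl]benzofuran F2. Vilsmeier–Haack formylation (POCl3, DMF) at C3, the enol-ether carbon conjugated with the C2 aryl ring, should then give 4-(benzyloxy)-2-[4-(benzyloxy)-2-methoxyphenyl]-6-methoxy-5-[3-methyl-3-(triethylsilyloxy)butyl]benzofuran-3-carbaldehyde F3. Aqueous acid as in step 13 removes the silyl ether and returns to the route at 25. This sequence brings back the competition between C3 and C7 in the formylation, which is why it is the fallback and not the route.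

**Step 8.**
- What may go wrong: hydrogen-atom transfer to the furan double bond, plain reduction of the alkene in place of oxygen trapping, or incomplete reduction of the peroxide.
- Fallback, from 12 back to 14: epoxidation of the trisubstituted alkene with mCPBA (NaHCO3 buffer, 0 °C) gives 4-(benzyloxy)-5-[(3,3-dimethyloxiran-2-yl)methyl]-6-methoxybenzofuran F4. Hydride opening with LiAlH4 at the less substituted epoxide carbon should then give the tertiary alcohol 14.

**Step 14.**
- What may go wrong: over-reduction of the formyl group (to the alcohol or the methyl group) or slow saturation of the furan bond while the second benzyl ether is still being cleaved.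
- Fallback, from 24 back to 26: the order of the last two steps is reversed. Hydrogenolysis of 24 (H2, Pd/C, EtOAc with a trace of Et3N), with the aldehyde still masked as the acetal, gives 3-(dimethoxymethyl)-2-(4-hydroxy-2-methoxyphenyl)-6-methoxy-5-[3-methyl-3-(triethylsilyloxy)butyl]benzofuran-4-ol F5. Brief treatment with dilute aqueous acid at room temperature hydrolyses acetal and silyl ether to 26; the exposure is kept short because the C4 phenol is now free.

**Step 2.**
- What may go wrong: a second O-alkylation, either of 4 or of the phenol of 5 once the ring has closed, and incomplete aldol closure.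
- Fallback, from 2 back to 6: one hydroxyl of 2 is protected first (MOMCl, i-Pr2NEt) as 2-hydroxy-4-methoxy-6-(methoxymethoxy)benzaldehyde F6. The annulation with 3 (K2CO3, DMF, 90 °C) on the single remaining hydroxyl gives ethyl 6-methoxy-4-(methoxymethoxy)benzofuran-2-carboxylate F7. Saponification followed by warm aqueous HCl in methanol removes the ester and the acetal protecting group and gives 6.

**Step 1.**
- What may go wrong: methylation of a second hydroxyl or of an ortho hydroxyl, giving a mixture that lowers the throughput.
- Fallback, from 1 back to 2: exhaustive methylation (MeI, K2CO3, DMF) gives 2,4,6-trimethoxybenzaldehyde F8. Chelation-controlled cleavage of the two methoxy groups ortho to the formyl group with excess AlCl3 in CH2Cl2 should then give 2, the para methoxy group lacking the carbonyl assistance.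

## Further compounds

F1 | step 12 | [4-(benzyloxy)-6-methoxy-5-[3-methyl-3-(triethylsilyloxy)butyl]benzofuran-2-yl]zinc chloride | Cl[Zn]c1cc2c(OCc3ccccc3)c(CCC(C)(C)O[Si](CC)(CC)CC)c(OC)cc2o1
F2 | step 12 | 4-(benzyloxy)-2-[4-(benzyloxy)-2-methoxyphenyl]-6-methoxy-5-[3-methyl-3-(triethylsilyloxy)butyl]benzofuran | COc1cc(OCc2ccccc2)ccc1-c1cc2c(OCc3ccccc3)c(CCC(C)(C)O[Si](CC)(CC)CC)c(OC)cc2o1
F3 | step 12 | 4-(benzyloxy)-2-[4-(benzyloxy)-2-methoxyphenyl]-6-methoxy-5-[3-methyl-3-(triethylsilyloxy)butyl]benzofuran-3-carbaldehyde | O=Cc1c(-c2ccc(OCc3ccccc3)cc2OC)oc2cc(OC)c(CCC(C)(C)O[Si](CC)(CC)CC)c(OCc3ccccc3)c12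
F4 | step 8 | 4-(benzyloxy)-5-[(3,3-dimethyloxiran-2-yl)methyl]-6-methoxybenzofuran (racemic) | COc1cc2occc2c(OCc3ccccc3)c1CC1OC1(C)C
F5 | step 14 | 3-(dimethoxymethyl)-2-(4-hydroxy-2-methoxyphenyl)-6-methoxy-5-[3-methyl-3-(triethylsilyloxy)butyl]benzofuran-4-ol | COC(OC)c1c(-c2ccc(O)cc2OC)oc2cc(OC)c(CCC(C)(C)O[Si](CC)(CC)CC)c(O)c12
F6 | step 2 | 2-hydroxy-4-methoxy-6-(methoxymethoxy)benzaldehyde | COCOc1cc(OC)cc(O)c1C=O
F7 | step 2 | ethyl 6-methoxy-4-(methoxymethoxy)benzofuran-2-carboxylate | CCOC(=O)c1cc2c(OCOC)cc(OC)cc2o1
F8 | step 1 | 2,4,6-trimethoxybenzaldehyde | COc1cc(OC)c(C=O)c(OC)c1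
A1 | alternative 1 | 4,6-dimethoxy-3-methylbenzofuran-2-carboxylic acid | COc1cc(OC)c2c(C)c(C(=O)O)oc2c1
A2 | alternative 1 | 3-chloro-5,7-dimethoxy-4-methyl-2H-chromen-2-one | COc1cc(OC)c2c(C)c(Cl)c(=O)oc2c1
A3 | alternative 2 | methyl 4-hydroxy-6-methoxy-2-[2-methoxy-4-(triisopropylsilyloxy)phenyl]-5-[3-methyl-3-(triethylsilyloxy)butyl]benzofuran-3-carboxylate | COC(=O)c1c(-c2ccc(O[Si](C(C)C)(C(C)C)C(C)C)cc2OC)oc2cc(OC)c(CCC(C)(C)O[Si](CC)(CC)CC)c(O)c12
A4 | alternative 2 | methyl 5-(2-diazoacetyl)-2-[2-methoxy-4-(triisopropylsilyloxy)phenyl]furan-3-carboxylate | COC(=O)c1cc(C(=O)C=[N+]=[N-])oc1-c1ccc(O[Si](C(C)C)(C(C)C)C(C)C)cc1OC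
A5 | alternative 2 | 1-methoxy-5-methyl-5-(triethylsilyloxy)hex-1-yne | COC#CCCC(C)(C)O[Si](CC)(CC)CC
A6 | alternative 3 | lactone-bridged methyl cis-2-[4-(benzyloxy)-2-methoxyphenyl]-6-methoxy-2,3-dihydrobenzofuran-3-carboxylate, C4 oxygen and C5 tied as a dihydrocoumarin (racemic, one enantiomer drawn) | COC(=O)[C@@H]1[C@H](c2ccc(OCc3ccccc3)cc2OC)Oc2cc(OC)c3CCC(=O)Oc3c21
A7 | alternative 3 | methyl 2-diazo-2-[7-{[4-(benzyloxy)-2-methoxyphenyl]methoxy}-5-methoxy-2-oxo-3,4-dihydro-2H-chromen-8-yl]acetate | COC(=O)C(=[N+]=[N-])c1c(OCc2ccc(OCc3ccccc3)cc2OC)cc(OC)c2CCC(=O)Oc12
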